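Count this bench in millimolar per hour, not in percent. Each flask is closed and stirred, holds solid X, and slowly fills with J.

| flask | X | remark | time |
|---|---|---|---|
| epsilon | 6.7 mM | run made earlier |  |
| theta | 24 mM | run made earlier |  |
| delta | 68 mM | run made earlier |  |
| Saturday's | 40 mM |  | 30 h |
| Friday's | 30 mM |  | 30 h |
| Wednesday's | 21 mM |  | 30 h |
| Sunday's | 8.0 mM |  | 30 h |
| Tuesday's | 60 mM |  | 30 h |

- epsilon (time / h: J / %, X / %): 4.00: 13.3, 86.8; 8.00: 25.9, 73.6; 12.0: 39.4, 60.9; 15.0: 49.3, 50.6; 20.0: 65.1, 34.5
- theta (time / h: J / %, X / %): 4.00: 3.5, 96.8; 8.00: 7.7, 93.0; 12.0: 11.1, 89.2; 15.0: 14.3, 86.2; 20.0: 18.1, 81.4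
- delta (time / h: J / %, X / %): 1.50: 0.5, 99.5; 3.00: 1.0, 99.0; 6.00: 1.9, 98.0; 12.0: 4.1, 95.9; 20.0: 7.4, 93.9

(scatter of a reading: 0.3 percentage points)

- given per volume of solution although it is solid: X
- the numbers in the tables scatter by 0.3 percentage points (one standard deviation)
- at the start none of X is in solution
- what has only dissolved of X counts as not reacted
- a reading or a percentage of J counts all its forms, free or not

- all flasks from highest to lowest amount of J, in percent of the X charged, at 30 h (Saturday's / Friday's / Wednesday's / Sunday's / Tuesday's)
- the amount of J, in percent of the X charged of the flask you put first, at 30 h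
- the amount of J, in percent of the X charged of the flask you put last, at 30 h

Start from the last readings. Epsilon's gives 0.218 mM/h: call this the output rate, the millimolar of J made per hour while X lasts. Theta, with more X, gives 0.217 mM/h. Delta's last pair of readings sums to 101.3%, so read delta at 12.0 h instead, which gives 0.232 mM/h. So treat the output as zero-order: the end state is J alone, and the percent reached is output rate times time over charge.

At 30 h expect about 81.8% in Sunday's and 10.9% in Tuesday's, with the flasks in reverse order of charge, Sunday's charge being the smallest. Add no X: in these runs more charge brought no clear gain in output, so expect a lower percent. Distrust Sunday's a little. At the output rate its X lasts 36.7 h, longer than the wait, but that leaves about 1.46 mM, below the 2.31 mM read in epsilon at its last reading.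

The forecast gives Sunday's > Wednesday's > Friday's > Saturday's > Tuesday's, with 81% and 11%, Sunday's slightly under my figure: “The rate is therefore zero-order, independent of charge, and steady in each run.”

The simulation gives Sunday's > Wednesday's > Friday's > Saturday's > Tuesday's, with 82.5% and 11.0%.

    G → J, rate k1*[G]/(1 + ([G]/sat1)) (0.590 mM, k = 140 /h)
    X ⇌ G, rate k2*(cs2 - [G]) while solid is left; crystals form when [G] > cs2 (solubility = 2.90 mM, k = 0.0760 /h)
    G ⇌ E (K = 1.90, k = 0.180 /h)
    G + J ⇌ Z, settled at all times (K = 92.0 /M)

The dissolving of X, the rate-limiting step, has a constant of 0.076 /h and supplies 0.220 mM/h while solid is left and G stays low, while G turns into J with a constant of 140 /h, and G stands at 0.0197% of Sunday's charge at 30.0 h. The output rate gives 81.8% for Sunday's against 82.5%, and for a neighbour of Tuesday's charged with 24 mM it gives 27.2% against 27.5%.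

The numbers in the tables come from a simulation for substances that don't exist; scatter was added.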